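## Retrosynthetic overview

1. Target ⇐ its sn-3 4-methoxybenzyl (PMB) ether; the final unmasking is oxidative and base-free, so the 1,2-diacyl pattern does not migrate.
2. Both trans-oxiranes ⇐ one flask: the dilithium bis(diynylide) of 3-O-PMB-1,2-bis(hepta-4,6-diynoyl)-sn-glycerol adds to two molecules of (R)-2-chloro-(6Z,8Z)-undeca-6,8-dienal, and both chloro-alkoxides close (2 C–C bonds, 2 rings, 2 carbinol centres set, 2 C–Cl centres inverted).
3. Chloroaldehyde ⇐ organocatalytic α-chlorination of (6Z,8Z)-undeca-6,8-dienal ⇐ zinc reduction of undeca-6,8-diyn-1-ol ⇐ Hay coupling of hept-6-yn-1-ol with but-1-yne.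
4. Bis-diyne diester ⇐ 3-O-PMB-sn-glycerol (from (S)-solketal) + hepta-4,6-diynoic acid (Cadiot–Chodkiewicz coupling of pent-4-ynoic acid).
5. Ring order: no ring is made until the penultimate step, where both oxiranes form together.

Assumption: (2S,5S)-2,5-diphenylpyrrolidine is taken to give the (2R)-chloroaldehyde (chlorine enters the enamine face away from the nearer phenyl group); if the measured sense is the opposite, the (2R,5R)-catalyst is used and nothing else changes.

## Route

Step 1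
Reactants: 1 hept-6-yn-1-ol; 2 but-1-yne (6 equiv)
Product: 3 undeca-6,8-diyn-1-ol
Conditions: CuCl (10 mol%), TMEDA (10 mol%), O2 (balloon), acetone, 0 °C, dry-ice condenser
Reagents that add atoms: none
Why: Glaser–Hay oxidative alkyne hetero-coupling (O2 is the terminal oxidant and water the only co-product), in which the large excess of cheap, volatile but-1-yne channels the alkynol into the cross-coupled diyne and both homodimers (non-polar octa-3,5-diyne, polar diol) are easily removed.

Step 2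
Reactants: 3 undeca-6,8-diyn-1-ol
Product: 4 (6Z,8Z)-undeca-6,8-dien-1-ol
Conditions: Zn dust activated with Cu(OAc)2 and AgNO3, MeOH/H2O (1:1), 40 °C
Reagents that add atoms: none
Why: Boland-type zinc semi-reduction, in which cis delivery of two hydrogens to each conjugated triple bond gives the Z,Z-diene without over-reduction.

Step 3
Reactants: 4 (6Z,8Z)-undeca-6,8-dien-1-ol
Product: 5 (6Z,8Z)-undeca-6,8-dienal
Conditions: Dess–Martin periodinane (1.2 equiv), CH2Cl2, 0 °C to rt
Reagents that add atoms: none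
Why: Dess–Martin oxidation of a primary alcohol stops at the aldehyde under near-neutral conditions that do not isomerise the Z,Z-diene.

Step 4
Reactants: 5 (6Z,8Z)-undeca-6,8-dienal
Product: 6 (2R,6Z,8Z)-2-chloroundeca-6,8-dienal
Conditions: NCS (1.2 equiv), (2S,5S)-2,5-diphenylpyrrolidine (10 mol%), CH2Cl2, 0 °C to rt; pentane, filter; used at once without chromatography
Reagents that add atoms: N-chlorosuccinimide, ClN1C(=O)CCC1=O
Why: Organocatalytic enamine α-chlorination, in which the C2-symmetric pyrrolidine enamine is chlorinated on the face away from the nearer phenyl group to set C2 as R (the later C9 of each acyl chain); the much more nucleophilic enamine outcompetes the diene for NCS.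

Step 5
Reactants: 7 pent-4-ynoic acid; 8 (bromoethynyl)trimethylsilane (1.05 equiv)
Product: 10 hepta-4,6-diynoic acid, via 7-(trimethylsilyl)hepta-4,6-diynoic acid 9 (not isolated)
Conditions: CuCl (5 mol%), NH2OH·HCl (0.3 equiv), n-BuNH2 (4 equiv), MeOH, 0 °C, under Ar; then K2CO3 (cat.), rt; 1 M HCl work-up
Reagents that add atoms: none
Why: Cadiot–Chodkiewicz sp–sp coupling of the terminal alkyne with the bromoalkyne, followed in the same flask by base-catalysed methanolysis of the very labile diynyl C–Si bond.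

Step 6
Reactants: 11 (S)-solketal [(S)-2,2-dimethyl-1,3-dioxolane-4-methanol, 1,2-O-isopropylidene-sn-glycerol]
Product: 12 (S)-4-[(4-methoxybenzyloxy)methyl]-2,2-dimethyl-1,3-dioxolane
Conditions: NaH (1.2 equiv), PMBCl (1.1 equiv), Bu4NI (cat.), THF/DMF, 0 °C to rt
Reagents that add atoms: 4-methoxybenzyl chloride, COc1ccc(CCl)cc1
Why: Williamson etherification of the sn-3 hydroxyl, which does not touch the stereocentre taken from the chiral pool.

Step 7
Reactants: 12 (S)-4-[(4-methoxybenzyloxy)methyl]-2,2-dimethyl-1,3-dioxolane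
Product: 13 (R)-3-(4-methoxybenzyloxy)propane-1,2-diol (3-O-PMB-sn-glycerol)
Conditions: AcOH/H2O (4:1), 40 °C
Reagents that add atoms: none
Why: Acid-catalysed acetonide hydrolysis, which the PMB ether survives; no bond to the stereocentre is broken (the descriptor changes only through CIP priorities).

Step 8
Reactants: 13 (R)-3-(4-methoxybenzyloxy)propane-1,2-diol; 10 hepta-4,6-diynoic acid (2.4 equiv)
Product: 14 (2S)-3-(4-methoxybenzyloxy)propane-1,2-diyl bis(hepta-4,6-diynoate) (3-O-PMB-1,2-bis-O-(hepta-4,6-diynoyl)-sn-glycerol)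
Conditions: DCC (2.5 equiv), DMAP (0.2 equiv), CH2Cl2, 0 °C to rt
Reagents that add atoms: none
Why: Steglich esterification acylates the primary and the secondary hydroxyl alike under conditions that terminal diynes tolerate.

Step 9
Reactants: 14 3-O-PMB-1,2-bis-O-(hepta-4,6-diynoyl)-sn-glycerol; 6 (2R,6Z,8Z)-2-chloroundeca-6,8-dienal (2.6 equiv)
Product: 17 3-O-(4-methoxybenzyl)-1,2-bis-O-[(8S,9S,13Z,15Z)-8,9-epoxyoctadeca-13,15-dien-4,6-diynoyl]-sn-glycerol, via dilithium bis-acetylide 15 (not isolated), via dilithium bis(chloro-alkoxide) 16 (not isolated)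
Conditions: LiN(SiMe3)2 (2.05 equiv), THF, −78 °C, 30 min; 6, −78 °C, 1 h; DMPU (10 equiv), −78 to 0 °C, 3 h; pH 7 buffer
Reagents that add atoms: none
Why: Acetylide addition to an α-chloroaldehyde followed by chlorohydrin-to-epoxide closure: the amide base removes the C(sp)–H (more acidic and kinetically faster to lose than the ester α-CH), each diynyllithium adds under Cornforth (polar Felkin–Anh) control to give the anti chloro-alkoxide (C8 set as S), and the 3-exo-tet SN2 closure inverts the (R)-C–Cl carbon to (S)-C–O, so both trans-(8S,9S)-oxiranes form in the same flask.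

Step 10
Reactants: 17 3-O-(4-methoxybenzyl)-1,2-bis-O-[(8S,9S,13Z,15Z)-8,9-epoxyoctadeca-13,15-dien-4,6-diynoyl]-sn-glycerol
Product: 18 1,2-bis-O-[(8S,9S,13Z,15Z)-8,9-epoxyoctadeca-13,15-dien-4,6-diynoyl]-sn-glycerol (glycerol C2 = S; CNP0301966.1)
Conditions: DDQ (1.3 equiv), CH2Cl2/pH 7 phosphate buffer (10:1), 0 °C; cold chromatography on boric acid-impregnated silica
Reagents that add atoms: none
Why: Oxidative PMB ether cleavage (hydride abstraction from the electron-rich benzylic position, then hydrolysis of the oxocarbenium ion) is buffered and base-free, so the oxiranes survive and the 1,2-diacyl pattern does not shift to 1,3.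

## Compound list

1 | hept-6-yn-1-ol | C#CCCCCCO | starting material
2 | but-1-yne | CCC#C | starting material
3 | undeca-6,8-diyn-1-ol | CCC#CC#CCCCCCO | intermediate
4 | (6Z,8Z)-undeca-6,8-dien-1-ol | CC/C=C\C=C/CCCCCO | intermediate
5 | (6Z,8Z)-undeca-6,8-dienal | CC/C=C\C=C/CCCCC=O | intermediate
6 | (2R,6Z,8Z)-2-chloroundeca-6,8-dienal | CC/C=C\C=C/CCC[C@@H](Cl)C=O | intermediate
7 | pent-4-ynoic acid | C#CCCC(=O)O | starting material
8 | (bromoethynyl)trimethylsilane | C[Si](C)(C)C#CBr | starting material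
9 | 7-(trimethylsilyl)hepta-4,6-diynoic acid (not isolated) | C[Si](C)(C)C#CC#CCCC(=O)O | intermediate
10 | hepta-4,6-diynoic acid | C#CC#CCCC(=O)O | intermediate
11 | (S)-solketal, 1,2-O-isopropylidene-sn-glycerol | CC1(C)OC[C@H](CO)O1 | starting material
12 | (S)-4-[(4-methoxybenzyloxy)methyl]-2,2-dimethyl-1,3-dioxolane | CC1(C)OC[C@H](COCc2ccc(OC)cc2)O1 | intermediate
13 | (R)-3-(4-methoxybenzyloxy)propane-1,2-diol (3-O-PMB-sn-glycerol) | OC[C@H](COCc1ccc(OC)cc1)O | intermediate
14 | (2S)-3-(4-methoxybenzyloxy)propane-1,2-diyl bis(hepta-4,6-diynoate) | C#CC#CCCC(=O)OC[C@H](COCc1ccc(OC)cc1)OC(=O)CCC#CC#C | intermediate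
15 | dilithium bis-acetylide of 14 (not isolated) | [Li]C#CC#CCCC(=O)OC[C@H](COCc1ccc(OC)cc1)OC(=O)CCC#CC#C[Li] | intermediate
16 | dilithium bis(alkoxide) of 3-O-PMB-1,2-bis-O-[(8S,9R,13Z,15Z)-9-chloro-8-hydroxyoctadeca-13,15-dien-4,6-diynoyl]-sn-glycerol (not isolated) | CC/C=C\C=C/CCC[C@H]([C@@H](O[Li])C#CC#CCCC(=O)OC[C@H](COCc1ccc(OC)cc1)OC(=O)CCC#CC#C[C@H](O[Li])[C@H](Cl)CCC/C=C\C=C/CC)Cl | intermediate
17 | 3-O-(4-methoxybenzyl)-1,2-bis-O-[(8S,9S,13Z,15Z)-8,9-epoxyoctadeca-13,15-dien-4,6-diynoyl]-sn-glycerol | CC/C=C\C=C/CCC[C@@H]1O[C@H]1C#CC#CCCC(=O)OC[C@H](COCc1ccc(OC)cc1)OC(=O)CCC#CC#C[C@@H]1O[C@H]1CCC/C=C\C=C/CC | intermediate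
18 | 1,2-bis-O-[(8S,9S,13Z,15Z)-8,9-epoxyoctadeca-13,15-dien-4,6-diynoyl]-sn-glycerol | CC/C=C\C=C/CCC[C@@H]1O[C@H]1C#CC#CCCC(=O)OC[C@H](CO)OC(=O)CCC#CC#C[C@@H]1O[C@H]1CCC/C=C\C=C/CC | target

## Step count and risks

Total step count: 10. Longest linear sequence: 6 steps (1 → 2 → 3 → 4 → 9 → 10).

Steps most likely to fail:

Step 9. The amide base may enolise the esters, the anti:syn ratio may erode, or the alkoxides may transesterify before they close. Because the two arms react independently, the ee of 6 and the diastereoselectivity multiply: at 95% ee and 15:1 dr only about four fifths of the product is the wanted isomer, and the rest must be removed by HPLC. The fallback sets out from 14 (with 6) and comes back at 17. It separates C–C bond formation from ring closure and avoids strong base: Me2Zn (6 equiv) with a catalytic ProPhenol ligand (the enantiomer matched to Si-face delivery) and Ph3P=O in toluene at 0 °C turns 14 into the bis(methylzinc acetylide) F1, which adds to 6 to give the bis(methylzinc alkoxide) F2. Aqueous NH4Cl releases the bis-chlorohydrin 3-O-PMB-1,2-bis-O-[(8S,9R,13Z,15Z)-9-chloro-8-hydroxyoctadeca-13,15-dien-4,6-diynoyl]-sn-glycerol F3. This is freed from syn isomers by chromatography and then closed twice with Cs2CO3 in MeCN at 0 °C to give 17.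

Step 10. DDQ may attack the Z,Z-dienes, and the 1,2-diacylglycerol can rearrange to the 1,3-isomer during isolation. The fallback sets out from 11 and comes back at 18, carrying the sn-3 oxygen as a silyl ether that buffered fluoride removes without an oxidant. TBDPSCl/imidazole in DMF gives 1,2-O-isopropylidene-3-O-(tert-butyldiphenylsilyl)-sn-glycerol F4, and AcOH/H2O gives 3-O-(tert-butyldiphenylsilyl)-sn-glycerol F5. DCC/DMAP with 10 gives 3-O-TBDPS-1,2-bis-O-(hepta-4,6-diynoyl)-sn-glycerol F6. The conditions of step 9 with 6 take this through the dilithium bis-acetylide F7 and the dilithium bis(chloro-alkoxide) F8 to the silylated bis-epoxide F9. Bu4NF/AcOH (1:1) in THF at 0 °C then gives 18.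

Step 5. The trimethylsilyl group may be lost before coupling, which gives bromoacetylene, homocoupling and triyne by-products, and 10 is a terminal diyne of limited stability. The fallback sets out from 7 and comes back at 10. It reverses the polarity of the coupling and uses a robust silyl group: NBS with AgNO3 (cat.) in acetone gives 5-bromopent-4-ynoic acid F10. This is coupled (CuCl, NH2OH·HCl, aqueous n-BuNH2, 0 °C) with ethynyltriisopropylsilane (1.5 equiv) to give the stable, chromatographable 7-(triisopropylsilyl)hepta-4,6-diynoic acid F11. Bu4NF in THF at 0 °C releases 10 just before step 8.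

Further compounds

F1 | step 9 | bis(methylzinc acetylide) of 14 | C[Zn]C#CC#CCCC(=O)OC[C@H](COCc1ccc(OC)cc1)OC(=O)CCC#CC#C[Zn]C
F2 | step 9 | bis(methylzinc alkoxide) of the bis-chlorohydrin | CC/C=C\C=C/CCC[C@H]([C@@H](O[Zn]C)C#CC#CCCC(=O)OC[C@H](COCc1ccc(OC)cc1)OC(=O)CCC#CC#C[C@H](O[Zn]C)[C@H](Cl)CCC/C=C\C=C/CC)Cl
F3 | step 9 | 3-O-PMB-1,2-bis-O-[(8S,9R,13Z,15Z)-9-chloro-8-hydroxyoctadeca-13,15-dien-4,6-diynoyl]-sn-glycerol | CC/C=C\C=C/CCC[C@H]([C@@H](O)C#CC#CCCC(=O)OC[C@H](COCc1ccc(OC)cc1)OC(=O)CCC#CC#C[C@H](O)[C@H](Cl)CCC/C=C\C=C/CC)Cl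
F4 | step 10 | 1,2-O-isopropylidene-3-O-(tert-butyldiphenylsilyl)-sn-glycerol | CC1(C)OC[C@H](CO[Si](c2ccccc2)(c2ccccc2)C(C)(C)C)O1
F5 | step 10 | 3-O-(tert-butyldiphenylsilyl)-sn-glycerol | OC[C@H](CO[Si](c1ccccc1)(c1ccccc1)C(C)(C)C)O
F6 | step 10 | 3-O-TBDPS-1,2-bis-O-(hepta-4,6-diynoyl)-sn-glycerol | C#CC#CCCC(=O)OC[C@H](CO[Si](c1ccccc1)(c1ccccc1)C(C)(C)C)OC(=O)CCC#CC#C
F7 | step 10 | dilithium bis-acetylide of F6 | [Li]C#CC#CCCC(=O)OC[C@H](CO[Si](c1ccccc1)(c1ccccc1)C(C)(C)C)OC(=O)CCC#CC#C[Li]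
F8 | step 10 | dilithium bis(chloro-alkoxide) of the 3-O-TBDPS series | CC/C=C\C=C/CCC[C@H]([C@@H](O[Li])C#CC#CCCC(=O)OC[C@H](CO[Si](c1ccccc1)(c1ccccc1)C(C)(C)C)OC(=O)CCC#CC#C[C@H](O[Li])[C@H](Cl)CCC/C=C\C=C/CC)Cl
F9 | step 10 | 3-O-TBDPS-1,2-bis-O-[(8S,9S,13Z,15Z)-8,9-epoxyoctadeca-13,15-dien-4,6-diynoyl]-sn-glycerol | CC/C=C\C=C/CCC[C@@H]1O[C@H]1C#CC#CCCC(=O)OC[C@H](CO[Si](c1ccccc1)(c1ccccc1)C(C)(C)C)OC(=O)CCC#CC#C[C@@H]1O[C@H]1CCC/C=C\C=C/CC
F10 | step 5 | 5-bromopent-4-ynoic acid | BrC#CCCC(=O)O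
F11 | step 5 | 7-(triisopropylsilyl)hepta-4,6-diynoic acid | CC(C)[Si](C(C)C)(C(C)C)C#CC#CCCC(=O)O
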